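**Strategy.** Ring A, the oxolane O7–C7–C8–C8'–C9' that carries the guaiacyl group (lignan numbering, primed atoms on the syringyl half), is disconnected across the O7–C9' ether bond and the bridgehead bond C8–C8'. The carbinol bridgehead C8' lies alpha and the methylene C9' beta to the benzylic carbon C7', so C9'–C8'–C7' is an aryl vinyl ketone in disguise, while O7–C7–C8(–C9–O) is an erythro 2,3-epoxy alcohol. One base-mediated operation (oxa-Michael addition of O7 to the enone, then 5-exo opening of the oxirane by the resulting enolate) forms both bonds, closes ring A and sets C8 by inversion. Enolate hydroxylation then installs the C8' hydroxyl, and ketone reduction with benzylic cyclisation closes ring B.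

Key step: step 5

Remark: aldehydes 1 and 4 are taken as commercial; the tartrate enantiomer in step 2 is assigned from the empirical face-selection rule of the titanium tartrate epoxidation.
Remark: compound 8 is written without a descriptor at C8' (oxolane C3), because this centre is epimerisable and both epimers converge in step 6; likewise C7' in 10 converges in step 8.

Step 1
Reactants: 1 4-(benzyloxy)-3-methoxybenzaldehyde
Product: 2 rac-1-[4-(benzyloxy)-3-methoxyphenyl]prop-2-en-1-ol
Conditions: CH2=CHMgBr, THF, −78 → 0 °C; then H2O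
Reagents that add atoms: vinylmagnesium bromide, C=C[Mg]Br
Why: Grignard addition of the vinyl nucleophile to the aryl aldehyde should give the racemic secondary allylic alcohol needed for the resolution; no stereocontrol is required here.

Step 2
Reactants: 2 rac-1-[4-(benzyloxy)-3-methoxyphenyl]prop-2-en-1-ol
Product: 3 (R)-[4-(benzyloxy)-3-methoxyphenyl][(2S)-oxiran-2-yl]methanol (erythro epoxy alcohol)
Conditions: Ti(OiPr)4 (0.1 equiv), D-(−)-diisopropyl tartrate (0.15 equiv), t-BuOOH (0.5 equiv), 4 Å MS, CH2Cl2, −20 °C; unreacted (R)-alcohol removed by chromatography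
Reagents that add atoms: tert-butyl hydroperoxide, CC(C)(C)OO
Why: Sharpless kinetic resolution, in which the titanium tartrate should epoxidise the (S)-carbinol fast and, as is general for secondary allylic alcohols, on the face that gives the erythro isomer, so that C7 is selected by the resolution and C8 is set by tartrate-controlled oxygen delivery.

Step 3
Reactants: 4 4-(benzyloxy)-3,5-dimethoxybenzaldehyde
Product: 5 rac-1-[4-(benzyloxy)-3,5-dimethoxyphenyl]prop-2-en-1-ol
Conditions: CH2=CHMgBr, THF, −78 → 0 °C; then H2O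
Reagents that add atoms: vinylmagnesium bromide, C=C[Mg]Br
Why: Grignard addition as in step 1; the carbinol centre is removed in step 4.

Step 4
Reactants: 5 rac-1-[4-(benzyloxy)-3,5-dimethoxyphenyl]prop-2-en-1-ol
Product: 6 1-[4-(benzyloxy)-3,5-dimethoxyphenyl]prop-2-en-1-one
Conditions: MnO2 (excess), CH2Cl2, rt; used at once
Reagents that add atoms: none
Why: MnO2 oxidation of the doubly activated (benzylic and allylic) alcohol should give the aryl vinyl ketone under neutral conditions that spare the polymerisation-prone enone.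

Step 5
Reactants: 3 (R)-[4-(benzyloxy)-3-methoxyphenyl][(2S)-oxiran-2-yl]methanol; 6 1-[4-(benzyloxy)-3,5-dimethoxyphenyl]prop-2-en-1-one
Product: 8 [(4R,5S)-5-[4-(benzyloxy)-3-methoxyphenyl]-4-(hydroxymethyl)oxolan-3-yl][4-(benzyloxy)-3,5-dimethoxyphenyl]methanone (C3 epimers), via oxa-Michael adduct 7 (not isolated)
Conditions: t-BuOK (0.1 equiv), THF/t-BuOH 10:1, −20 °C; then t-BuOK (1.1 equiv), −20 °C → rt; AcOH
Reagents that add atoms: none
Why: Proposed new method: a Michael-initiated ring closure in which catalytic alkoxide adds O7 of 3 to the CH2 terminus of enone 6 (oxa-Michael addition, giving the O7–C9' bond in neutral 7) and, once the enone is consumed, the potassium enolate of 7 opens the oxirane at its internal carbon C8 (giving the C8–C8' bond); the closest known reaction types are the base-catalysed oxa-Michael addition of alcohols to vinyl ketones and the Stork-type intramolecular opening of epoxides by nitrile-stabilised carbanions and ketone enolates. Ring A closes in the 5-exo-tet mode, which should be preferred over 6-endo attack at the terminal CH2 because only the exo trajectory lies collinear with the breaking C–O bond within the tether. C8 is set by stereospecific inversion at the (S)-oxirane carbon while the C7 carbinol centre is carried through unchanged, so the erythro epoxy alcohol translates into the trans arrangement of aryl and hydroxymethyl groups; C8' remains epimerisable and is fixed in step 6. The step needs O–C bond formation to be complete before enolate and free enone coexist (secured by running the first stage with catalytic base and t-BuOH as proton source, which also keeps the free epoxy alkoxide, and with it Payne rearrangement, at a low level) and C- rather than O-alkylation of the enolate (secured by the five-membered transition state).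

Step 6
Reactants: 8 [(4R,5S)-5-[4-(benzyloxy)-3-methoxyphenyl]-4-(hydroxymethyl)oxolan-3-yl][4-(benzyloxy)-3,5-dimethoxyphenyl]methanone (C3 epimers)
Product: 9 [(3S,4R,5S)-5-[4-(benzyloxy)-3-methoxyphenyl]-3-hydroxy-4-(hydroxymethyl)oxolan-3-yl][4-(benzyloxy)-3,5-dimethoxyphenyl]methanone
Conditions: KN(SiMe3)2 (2.3 equiv), THF, −78 → −40 °C; 2-(phenylsulfonyl)-3-phenyloxaziridine, −78 °C; AcOH
Reagents that add atoms: 2-(phenylsulfonyl)-3-phenyloxaziridine, O=S(=O)(c1ccccc1)N1OC1c1ccccc1
Why: Electrophilic hydroxylation of the potassium enolate (the primary hydroxyl riding as its alkoxide) by the N-sulfonyloxaziridine, in which both epimers of 8 converge on one enolate and the new C8' centre should be set by attack anti to the adjacent CH2O substituent on C8, placing OH trans and the aroyl group cis to C9.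

Step 7
Reactants: 9 [(3S,4R,5S)-5-[4-(benzyloxy)-3-methoxyphenyl]-3-hydroxy-4-(hydroxymethyl)oxolan-3-yl][4-(benzyloxy)-3,5-dimethoxyphenyl]methanone
Product: 10 (3S,4R,5S)-5-[4-(benzyloxy)-3-methoxyphenyl]-3-{[4-(benzyloxy)-3,5-dimethoxyphenyl](hydroxy)methyl}-4-(hydroxymethyl)oxolan-3-ol (both C7' carbinol epimers)
Conditions: NaBH4, MeOH, 0 °C
Reagents that add atoms: none
Why: Borohydride reduction of the aryl ketone should give the benzylic alcohol, whose C7' configuration is irrelevant because step 8 passes through a planar benzylic cation.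

Step 8
Reactants: 10 (3S,4R,5S)-5-[4-(benzyloxy)-3-methoxyphenyl]-3-{[4-(benzyloxy)-3,5-dimethoxyphenyl](hydroxy)methyl}-4-(hydroxymethyl)oxolan-3-ol
Product: 11 (1S,2R,5R,6S)-2-[4-(benzyloxy)-3,5-dimethoxyphenyl]-6-[4-(benzyloxy)-3-methoxyphenyl]-3,7-dioxabicyclo[3.3.0]octan-1-ol (di-O-benzylfraxiresinol)
Conditions: 10-camphorsulfonic acid (cat.), CH2Cl2, 0 °C → rt
Reagents that add atoms: none
Why: Acid-catalysed cyclodehydration (intramolecular SN1 etherification) in which the p-alkoxybenzyl cation at C7' is captured by the C9 hydroxyl to close ring B, the cis ring fusion being enforced by the bicyclo[3.3.0] framework and C7' being set by the aryl group taking the exo (convex) position.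

Step 9
Reactants: 11 di-O-benzylfraxiresinol
Product: 12 fraxiresinol, (1S,2R,5R,6S)-2-(4-hydroxy-3,5-dimethoxyphenyl)-6-(4-hydroxy-3-methoxyphenyl)-3,7-dioxabicyclo[3.3.0]octan-1-ol
Conditions: H2 (1 atm), Pd/C (10%), EtOAc, rt, stopped at full conversion
Reagents that add atoms: none
Why: Hydrogenolysis of the two aryl benzyl ethers over palladium on carbon should be much faster under neutral conditions than cleavage of the cyclic benzylic ethers and releases both phenols without touching a stereocentre.

**Compound list**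

1 | 4-(benzyloxy)-3-methoxybenzaldehyde | COc1cc(C=O)ccc1OCc1ccccc1 | starting material
2 | rac-1-[4-(benzyloxy)-3-methoxyphenyl]prop-2-en-1-ol | COc1cc(C(O)C=C)ccc1OCc1ccccc1 | intermediate
3 | (R)-[4-(benzyloxy)-3-methoxyphenyl][(2S)-oxiran-2-yl]methanol | COc1cc([C@@H](O)[C@@H]2CO2)ccc1OCc1ccccc1 | intermediate
4 | 4-(benzyloxy)-3,5-dimethoxybenzaldehyde | COc1cc(C=O)cc(OC)c1OCc1ccccc1 | starting material
5 | rac-1-[4-(benzyloxy)-3,5-dimethoxyphenyl]prop-2-en-1-ol | COc1cc(C(O)C=C)cc(OC)c1OCc1ccccc1 | intermediate
6 | 1-[4-(benzyloxy)-3,5-dimethoxyphenyl]prop-2-en-1-one | COc1cc(C(=O)C=C)cc(OC)c1OCc1ccccc1 | intermediate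
7 | 3-{(R)-[4-(benzyloxy)-3-methoxyphenyl][(2S)-oxiran-2-yl]methoxy}-1-[4-(benzyloxy)-3,5-dimethoxyphenyl]propan-1-one (oxa-Michael adduct, not isolated) | COc1cc([C@@H](OCCC(=O)c2cc(OC)c(OCc3ccccc3)c(OC)c2)[C@@H]2CO2)ccc1OCc1ccccc1 | intermediate
8 | [(4R,5S)-5-[4-(benzyloxy)-3-methoxyphenyl]-4-(hydroxymethyl)oxolan-3-yl][4-(benzyloxy)-3,5-dimethoxyphenyl]methanone (C3 epimers) | COc1cc([C@H]2OCC(C(=O)c3cc(OC)c(OCc4ccccc4)c(OC)c3)[C@@H]2CO)ccc1OCc1ccccc1 | intermediate
9 | [(3S,4R,5S)-5-[4-(benzyloxy)-3-methoxyphenyl]-3-hydroxy-4-(hydroxymethyl)oxolan-3-yl][4-(benzyloxy)-3,5-dimethoxyphenyl]methanone | COc1cc([C@H]2OC[C@](O)(C(=O)c3cc(OC)c(OCc4ccccc4)c(OC)c3)[C@@H]2CO)ccc1OCc1ccccc1 | intermediate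
10 | (3S,4R,5S)-5-[4-(benzyloxy)-3-methoxyphenyl]-3-{[4-(benzyloxy)-3,5-dimethoxyphenyl](hydroxy)methyl}-4-(hydroxymethyl)oxolan-3-ol (C7' epimers) | COc1cc([C@H]2OC[C@](O)(C(O)c3cc(OC)c(OCc4ccccc4)c(OC)c3)[C@@H]2CO)ccc1OCc1ccccc1 | intermediate
11 | (1S,2R,5R,6S)-2-[4-(benzyloxy)-3,5-dimethoxyphenyl]-6-[4-(benzyloxy)-3-methoxyphenyl]-3,7-dioxabicyclo[3.3.0]octan-1-ol | COc1cc([C@H]2OC[C@]3(O)[C@@H](c4cc(OC)c(OCc5ccccc5)c(OC)c4)OC[C@H]23)ccc1OCc1ccccc1 | intermediate
12 | fraxiresinol, (1S,2R,5R,6S)-2-(4-hydroxy-3,5-dimethoxyphenyl)-6-(4-hydroxy-3-methoxyphenyl)-3,7-dioxabicyclo[3.3.0]octan-1-ol | COc1cc([C@H]2OC[C@]3(O)[C@@H](c4cc(OC)c(O)c(OC)c4)OC[C@H]23)ccc1O | target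

**Total step count:** 9. **Longest linear sequence:** 7 (steps 1, 2, 5, 6, 7, 8, 9).

**Steps most likely to fail**

1. Step 5 (proposed new method). What may go wrong: Michael oligomerisation of the enone by the intermediate enolate, Payne rearrangement of the epoxy alkoxide, retro-oxa-Michael ring opening of the product enolate, or a ring closure that is too slow for a ketone enolate. Fallback with known chemistry, setting out from 3 and returning at 8: cyanoethylation of 3 with acrylonitrile under catalytic t-BuOK should give 3-{(R)-[4-(benzyloxy)-3-methoxyphenyl][(2S)-oxiran-2-yl]methoxy}propanenitrile F1. Treatment with KN(SiMe3)2 in toluene then effects the Stork epoxynitrile cyclisation (5-exo, inversion at the oxirane carbon) to (4R,5S)-5-[4-(benzyloxy)-3-methoxyphenyl]-4-(hydroxymethyl)oxolane-3-carbonitrile F2. The aryl ketone is completed by adding excess [4-(benzyloxy)-3,5-dimethoxyphenyl]magnesium bromide F4 and hydrolysing the ketimine with aqueous acid, which returns 8. F4 is made with magnesium from 5-bromo-2-(benzyloxy)-1,3-dimethoxybenzene F3, itself obtained by benzylation of commercial 4-bromo-2,6-dimethoxyphenol.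

2. Step 6. What may go wrong: β-elimination of the ring alkoxide from the potassium enolate (ring opening of the oxolane), or oxidant attack on the wrong face. Fallback setting out from 8 and returning at 9: soft enolisation with Me3SiOTf and Et3N in CH2Cl2, which avoids a free enolate, should give the bis(trimethylsilyl) compound {(4R,5S)-5-[4-(benzyloxy)-3-methoxyphenyl]-4-[(trimethylsilyloxy)methyl]oxolan-3-ylidene}[4-(benzyloxy)-3,5-dimethoxyphenyl]methyl trimethylsilyl ether F5. Rubottom oxidation with m-CPBA (NaHCO3 buffer) anti to the now bulkier CH2OSiMe3 group, followed by desilylation with citric acid in MeOH, gives 9.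

3. Step 8. What may go wrong: a pinacol-type 1,2-shift in the benzylic cation next to the tertiary carbinol, or acid-induced epimerisation at C7 through reversible opening of ring A. Fallback setting out from 10 and returning at 12 (bypassing 11 and step 9): hydrogenolysis first (H2, Pd/C, EtOAc) should give (3S,4R,5S)-5-(4-hydroxy-3-methoxyphenyl)-3-[hydroxy(4-hydroxy-3,5-dimethoxyphenyl)methyl]-4-(hydroxymethyl)oxolan-3-ol F6. With the syringyl phenol free, ring B can close under near-neutral conditions (catalytic pyridinium p-toluenesulfonate in aqueous THF) through the syringyl para-quinone methide F7, which the primary hydroxyl captures with the aryl group exo, giving 12 directly.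

**Further compounds**

F1 | step 5 | 3-{(R)-[4-(benzyloxy)-3-methoxyphenyl][(2S)-oxiran-2-yl]methoxy}propanenitrile | COc1cc([C@@H](OCCC#N)[C@@H]2CO2)ccc1OCc1ccccc1
F2 | step 5 | (4R,5S)-5-[4-(benzyloxy)-3-methoxyphenyl]-4-(hydroxymethyl)oxolane-3-carbonitrile (C3 epimers) | COc1cc([C@H]2OCC(C#N)[C@@H]2CO)ccc1OCc1ccccc1
F3 | step 5 | 5-bromo-2-(benzyloxy)-1,3-dimethoxybenzene | COc1cc(Br)cc(OC)c1OCc1ccccc1
F4 | step 5 | [4-(benzyloxy)-3,5-dimethoxyphenyl]magnesium bromide | COc1cc([Mg]Br)cc(OC)c1OCc1ccccc1
F5 | step 6 | {(4R,5S)-5-[4-(benzyloxy)-3-methoxyphenyl]-4-[(trimethylsilyloxy)methyl]oxolan-3-ylidene}[4-(benzyloxy)-3,5-dimethoxyphenyl]methyl trimethylsilyl ether | COc1cc([C@H]2OCC(=C(O[Si](C)(C)C)c3cc(OC)c(OCc4ccccc4)c(OC)c3)[C@@H]2CO[Si](C)(C)C)ccc1OCc1ccccc1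
F6 | step 8 | (3S,4R,5S)-5-(4-hydroxy-3-methoxyphenyl)-3-[hydroxy(4-hydroxy-3,5-dimethoxyphenyl)methyl]-4-(hydroxymethyl)oxolan-3-ol (C7' epimers) | COc1cc([C@H]2OC[C@](O)(C(O)c3cc(OC)c(O)c(OC)c3)[C@@H]2CO)ccc1O
F7 | step 8 | syringyl para-quinone methide, 4-{[(3S,4R,5S)-3-hydroxy-5-(4-hydroxy-3-methoxyphenyl)-4-(hydroxymethyl)oxolan-3-yl]methylidene}-2,6-dimethoxycyclohexa-2,5-dien-1-one | COc1cc([C@H]2OC[C@](O)(C=C3C=C(OC)C(=O)C(OC)=C3)[C@@H]2CO)ccc1O
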